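The north run loses Sbt at 7.54 × 10⁻⁴ M min⁻¹ over its first 14 min. The south run has the same c(Ptn) and 3.00 times the c(Sbt), yet it loses Sbt at 0.00121 M min⁻¹, only 1.60 times as fast. Bound and free are read together, so the Sbt lost is the Pdt made.

in all of them: Ctl 5.00 × 10⁻⁴ M

| charge | Sbt | Ptn | time |
|---|---|---|---|
| north | 0.0500 M | 0.0600 M |  |
| north-west | 0.0250 M | 0.0350 M |  |
| south | 0.150 M | 0.0600 M |  |
| west | 0.150 M | 0.120 M | 84 min |

| north run: time / min | north run: [Sbt] / M | north-west run: time / min | north-west run: [Sbt] / M | south run: time / min | south run: [Sbt] / M |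
|---|---|---|---|---|---|
| 14 | 0.03945 | 14 | 0.01967 | 14 | 0.13308 |
| 28 | 0.03454 | 28 | 0.01678 | 28 | 0.12393 |
| 42 | 0.03161 | 42 | 0.01537 | 42 | 0.11798 |
| 56 | 0.02977 | 56 | 0.01444 | 56 | 0.11487 |
| 70 | 0.02860 | 70 | 0.01416 | 70 | 0.11309 |
| 84 | 0.02806 | 84 | 0.01403 | 84 | 0.11141 |

(standard deviation of a reading: 2 × 10⁻⁴ M)

1. the power of [Ptn] that the first rate follows, about the charge of the north run; measure it at two percent of Sbt made into Pdt
2. the power of [Sbt] that the first rate follows, about the charge of the north run; measure it at two percent of Sbt made into Pdt (one fixed amount of Pdt, the same in the runs compared)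
3. Sbt in the west run at 84 min, as a share of the Sbt charged

- Overall: Sbt + Ptn -> Pdt, with Ctl as catalyst.
- Constant volume, constant temperature.
- Bound and free are read together.
- "The second partner" is Ptn.
- An order is taken over about fifteen percent of the charge, up and down.

My first try is two steps in series. The reciprocal of the rate is then A/c(Sbt) + B/c(Ptn). The north and south runs give A = 37.5 min and B = 34.7 min. Call λ = B/A the balance ratio, the c(Ptn)/c(Sbt) at which the two terms are equal: 0.925. Each order is the share of its own term, so the orders sum to 1. At the north charge I get 0.565 in Sbt and 0.435 in Ptn. Neither term is a rate-limiting step there.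

But two constants drawn from two runs prove nothing. So test them on the north-west run. The law gives 4.02 × 10⁻⁴ M min⁻¹, and the readings give 3.81 × 10⁻⁴ M min⁻¹. The law is higher, and the gap is 1.47 times one reading's scatter over that window, which is 1.43 × 10⁻⁵ M min⁻¹.

A second doubt: these are window averages, and the runs stall. If the fade takes the same share in each run, it scales A and B alike and leaves λ alone. Test that with the exposure, the loss by 84 min over the window rate. It is 29.1 min for north, 28.8 min for north-west and 31.9 min for south.

For the west run the law gives 0.00186 M min⁻¹. With the south exposure, from the run with the same c(Sbt), the loss is 0.0593 M, which leaves 60.5% of the Sbt.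

The forecast says “The rate is therefore saturating”. It gives 0.7 (0.45 to 1) in Ptn, 0.5 (0.3 to 0.75) in Sbt and 60% (54% to 67%) for the west run. Its orders sum to 1.20, so its Ptn order stands above mine.

    Ctl + Sbt → Ctl.Sbt (88.20 L mol⁻¹ min⁻¹)
    Ctl.Sbt + Ptn → Pdt + Ctl (74.40 L mol⁻¹ min⁻¹)
    Ptn → L (0.01062 min⁻¹)
    Ctl → G (0.06900 min⁻¹)

The flask gives 0.52 in Ptn, 0.55 in Sbt and 61.0% for the west run. The forecast's Ptn order is 1.35 times the flask's. The west run stands 0.50 percentage points from the figure built on λ. Now use λ on the north-west run against the north run, with the charges put in. The rate ratio comes to 0.533. Where two percent of the north Sbt has turned, the north-west run makes Pdt at 5.3 × 10⁻⁴ M min⁻¹ and the north run at 0.0010 M min⁻¹, a ratio of 0.507.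

The numbers in the tables stem from a simulated flask on assumed constants; noise was put on by code.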